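## Plan

- Numbering: ring A is the dihydrofuran ring (O1, C2, C3, C3a, C7a); ring B is the six-membered carbocycle (C3a, C4, C5, C6, C7, C7a).
- Cuts, in retrosynthetic order: C3a–CH2 of the allyl group (dearomatising allylation of a C6 phenol); the C3 methyl group back to a methyl ester; C2–C3 (carbenoid C–H insertion, opens ring A); O1–C2 (benzyl ether formation); C3a–C3 (arylation of malonate by an aryl bromide).
- Enabling feature: C2 is a benzylic ether carbon bonded to O1 and to the trimethoxyphenyl ring, and C3 sits on the ring B carbon C3a next to C7a–O1. A carbenoid at C3 is therefore 1,5-related to the C2–H bond of an O1 benzyl ether and can close ring A by inserting into it.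
- Forward order: ring B is bought as an arene; O1 is freed and benzylated; the acetate arm is attached at C3a; ring A closes in step 7; ring B is dearomatised in the last step.
- Stereochemistry: C2 and C3 (cis) come from the chiral carboxylate ligands of the rhodium catalyst in step 7 and are carried on without base or acid. C3a comes from substrate control, the allyl group entering anti to the cis C3 methyl and C2 aryl groups.

Key step: step 7

Assumption: the S-configured catalyst is taken to deliver the (2R,3S) ester; the sense of induction is to be confirmed on the first run, and if it is the opposite, the mirror-image catalyst Rh2(R-PTTL)4 (from D-tert-leucine) is used with no other change.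

## Route

Step 1
Reactants: 1 2-bromo-5-hydroxy-4-methoxybenzaldehyde; 2 benzyl bromide
Product: 3 5-(benzyloxy)-2-bromo-4-methoxybenzaldehyde
Conditions: BnBr, K2CO3, DMF, rt
Reagents that add atoms: benzyl bromide, BrCc1ccccc1
Why: Williamson ether synthesis on the only phenol; the benzyl ether masks the future O6 through the basic, hydridic and carbenoid steps that follow.

Step 2
Reactants: 3 5-(benzyloxy)-2-bromo-4-methoxybenzaldehyde; 4 3-chloroperbenzoic acid (mCPBA)
Product: 6 5-(benzyloxy)-2-bromo-4-methoxyphenol, via aryl formate 5 (not isolated)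
Conditions: mCPBA, CH2Cl2, 0 °C to rt; aqueous NaHCO3 wash; then K2CO3 (0.2 equiv), MeOH, rt
Reagents that add atoms: 3-chloroperbenzoic acid, OOC(=O)c1cccc(Cl)c1
Why: Baeyer–Villiger oxidation of an electron-rich benzaldehyde (Dakin-type), in which the aryl group activated by the para methoxy group migrates to oxygen, followed by methanolysis of the formate to free the phenol that becomes O1.

Step 3
Reactants: 6 5-(benzyloxy)-2-bromo-4-methoxyphenol; 7 5-(bromomethyl)-1,2,3-trimethoxybenzene
Product: 8 1-(benzyloxy)-4-bromo-2-methoxy-5-[(3,4,5-trimethoxybenzyl)oxy]benzene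
Conditions: K2CO3, DMF, 50 °C
Reagents that add atoms: 5-(bromomethyl)-1,2,3-trimethoxybenzene, COc1cc(CBr)cc(OC)c1OC
Why: Williamson ether synthesis with a reactive benzylic bromide; it installs the O1–CH2Ar unit whose benzylic carbon becomes C2.

Step 4
Reactants: 8 1-(benzyloxy)-4-bromo-2-methoxy-5-[(3,4,5-trimethoxybenzyl)oxy]benzene; 9 dimethyl malonate
Product: 10 dimethyl 2-{4-(benzyloxy)-5-methoxy-2-[(3,4,5-trimethoxybenzyl)oxy]phenyl}propanedioate
Conditions: Pd(OAc)2 (3 mol%), P(t-Bu)3·HBF4 (6 mol%), K3PO4, toluene, 80 °C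
Reagents that add atoms: dimethyl malonate, COC(=O)CC(=O)OC
Why: Palladium-catalysed α-arylation of a malonate enolate, in which the bulky electron-rich phosphine drives oxidative addition into the electron-rich ortho-alkoxy aryl bromide and reductive elimination of the hindered aryl–carbon bond, forming C3a–C3.

Step 5
Reactants: 10 dimethyl 2-{4-(benzyloxy)-5-methoxy-2-[(3,4,5-trimethoxybenzyl)oxy]phenyl}propanedioate
Product: 11 methyl 2-{4-(benzyloxy)-5-methoxy-2-[(3,4,5-trimethoxybenzyl)oxy]phenyl}acetate
Conditions: LiCl, H2O, DMSO, 130 °C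
Reagents that add atoms: none
Why: Krapcho dealkoxycarbonylation, in which chloride demethylates one ester, CO2 is lost and the aryl-stabilised carbanion is protonated by water, while the ethers are inert.

Step 6
Reactants: 11 methyl 2-{4-(benzyloxy)-5-methoxy-2-[(3,4,5-trimethoxybenzyl)oxy]phenyl}acetate; 12 4-acetamidobenzenesulfonyl azide (p-ABSA)
Product: 13 methyl 2-{4-(benzyloxy)-5-methoxy-2-[(3,4,5-trimethoxybenzyl)oxy]phenyl}-2-diazoacetate
Conditions: p-ABSA, DBU, MeCN, 0 °C to rt
Reagents that add atoms: 4-acetamidobenzenesulfonyl azide, CC(=O)Nc1ccc(cc1)S(=O)(=O)N=[N+]=[N-]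
Why: Regitz diazo transfer to the enolate of an arylacetate, the standard entry to aryldiazoacetates; the sulfonamide by-product is removed by filtration and washing.

Step 7
Reactants: 13 methyl 2-{4-(benzyloxy)-5-methoxy-2-[(3,4,5-trimethoxybenzyl)oxy]phenyl}-2-diazoacetate
Product: 14 methyl (2R,3S)-6-(benzyloxy)-5-methoxy-2-(3,4,5-trimethoxyphenyl)-2,3-dihydro-1-benzofuran-3-carboxylate (cis)
Conditions: Rh2(S-PTTL)4 [dirhodium tetrakis(N-phthaloyl-(S)-tert-leucinate)] (1 mol%), toluene, −78 to −40 °C
Reagents that add atoms: none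
Why: Loss of N2 from 13 on the divalent-rhodium dimer gives an electrophilic donor/acceptor carbenoid at the future C3, which inserts into the benzylic C2–H bond of the trimethoxybenzyl ether through a concerted, hydride-transfer-like three-centre transition state and so forms C2–C3. The closest known reaction type is the enantioselective intramolecular C–H insertion of 2-(benzyloxy)aryl diazoacetates into the benzylic ether C–H bond, which gives cis-2-aryl-2,3-dihydrobenzofuran-3-carboxylates under phthalimide-protected amino-acid carboxylates of divalent rhodium. Ring A (O1, C2, C3, C3a, C7a) closes by 1,5-insertion, the five-membered ring arising through a five-centre cyclic array. C3 is set by the chiral carboxylate ligands, which fix the carbenoid face that meets the C–H bond, and C2 is set by the same ligands, which select one of the two enantiotopic benzylic hydrogens and hold the aryl group syn to the ester, so that the kinetic cis (2R,3S) isomer should result. The step needs site selectivity, chemoselectivity over oxonium ylide formation, and cis diastereoselectivity with enantioselectivity. The first is secured because only the C–H bonds next to O1 are within reach (the O6 benzyl ether is para to the carbenoid carbon), the second by the hydridic, doubly activated C2–H bond at low temperature, and the third by the ligands, with base excluded afterwards.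

Step 8
Reactants: 14 methyl (2R,3S)-6-(benzyloxy)-5-methoxy-2-(3,4,5-trimethoxyphenyl)-2,3-dihydro-1-benzofuran-3-carboxylate
Product: 15 [(2R,3R)-6-(benzyloxy)-5-methoxy-2-(3,4,5-trimethoxyphenyl)-2,3-dihydro-1-benzofuran-3-yl]methanol
Conditions: LiAlH4, THF, −78 to 0 °C
Reagents that add atoms: none
Why: Hydride reduction of the ester to the primary alcohol, run cold so that reduction outruns enolisation and the base-labile cis C3 centre is kept (the C3 descriptor changes only because the priorities change).

Step 9
Reactants: 15 [(2R,3R)-6-(benzyloxy)-5-methoxy-2-(3,4,5-trimethoxyphenyl)-2,3-dihydro-1-benzofuran-3-yl]methanol; 16 methanesulfonyl chloride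
Product: 17 [(2R,3R)-6-(benzyloxy)-5-methoxy-2-(3,4,5-trimethoxyphenyl)-2,3-dihydro-1-benzofuran-3-yl]methyl methanesulfonate
Conditions: MsCl, Et3N, CH2Cl2, 0 °C
Reagents that add atoms: methanesulfonyl chloride, CS(=O)(=O)Cl
Why: Sulfonylation of the primary alcohol turns the oxygen into a leaving group without touching C2 or C3.

Step 10
Reactants: 17 [(2R,3R)-6-(benzyloxy)-5-methoxy-2-(3,4,5-trimethoxyphenyl)-2,3-dihydro-1-benzofuran-3-yl]methyl methanesulfonate
Product: 18 (2R,3S)-6-(benzyloxy)-5-methoxy-3-methyl-2-(3,4,5-trimethoxyphenyl)-2,3-dihydro-1-benzofuran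
Conditions: LiEt3BH, THF, 0 °C to rt
Reagents that add atoms: none
Why: SN2 displacement of the primary mesylate by the strongly nucleophilic, weakly basic triethylborohydride converts CH2OMs into the C3 methyl group with no bond to a stereocentre broken.

Step 11
Reactants: 18 (2R,3S)-6-(benzyloxy)-5-methoxy-3-methyl-2-(3,4,5-trimethoxyphenyl)-2,3-dihydro-1-benzofuran
Product: 19 (2R,3S)-5-methoxy-3-methyl-2-(3,4,5-trimethoxyphenyl)-2,3-dihydro-1-benzofuran-6-ol
Conditions: H2 (1 atm), 10% Pd/C, EtOAc, rt, stopped at full conversion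
Reagents that add atoms: none
Why: Hydrogenolysis of the primary benzyl aryl ether, which is much faster than cleavage of the hindered, secondary, cyclic C2–O1 bond under neutral conditions.

Step 12
Reactants: 19 (2R,3S)-5-methoxy-3-methyl-2-(3,4,5-trimethoxyphenyl)-2,3-dihydro-1-benzofuran-6-ol; 20 allyl methyl carbonate
Product: 22 (2R,3S,3aS)-5-methoxy-3-methyl-3a-(prop-2-en-1-yl)-2-(3,4,5-trimethoxyphenyl)-3,3a-dihydro-1-benzofuran-6(2H)-one, via O-allyl ether 21 (not isolated)
Conditions: Pd2(dba)3 (5 mol%), PPh3 (20 mol%), allyl methyl carbonate (1.2 equiv), toluene, rt then 80 °C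
Reagents that add atoms: allyl methyl carbonate, C=CCOC(=O)OC
Why: Proposed new method: oxidative addition of zerovalent palladium to 20 gives a π-allyl complex of divalent palladium and, after loss of CO2, methoxide, which deprotonates 19; the phenoxide is expected to close first to the O-allyl ether 21, which is re-ionised on warming, and the ion pair should then recombine at C3a, the ring B carbon para to the phenoxide oxygen and ortho to O1, from the face opposite the cis C3 methyl and C2 aryl groups, which sets (3aS) with the allyl group trans to the methyl group and gives a cross-conjugated dienone that cannot rearomatise; the closest known reaction types are the Tsuji–Trost-type intermolecular allylic dearomatisation of 1-substituted 2-naphthols and of acylphloroglucinols and the intramolecular ipso-allylation of para-substituted phenols.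

## Compound list

1 | 2-bromo-5-hydroxy-4-methoxybenzaldehyde | O=Cc1cc(O)c(OC)cc1Br | starting material
2 | benzyl bromide | BrCc1ccccc1 | starting material
3 | 5-(benzyloxy)-2-bromo-4-methoxybenzaldehyde | O=Cc1cc(OCc2ccccc2)c(OC)cc1Br | intermediate
4 | 3-chloroperbenzoic acid (mCPBA) | OOC(=O)c1cccc(Cl)c1 | starting material
5 | 5-(benzyloxy)-2-bromo-4-methoxyphenyl formate | O=COc1cc(OCc2ccccc2)c(OC)cc1Br | intermediate
6 | 5-(benzyloxy)-2-bromo-4-methoxyphenol | Oc1cc(OCc2ccccc2)c(OC)cc1Br | intermediate
7 | 5-(bromomethyl)-1,2,3-trimethoxybenzene | COc1cc(CBr)cc(OC)c1OC | starting material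
8 | 1-(benzyloxy)-4-bromo-2-methoxy-5-[(3,4,5-trimethoxybenzyl)oxy]benzene | COc1cc(Br)c(OCc2cc(OC)c(OC)c(OC)c2)cc1OCc1ccccc1 | intermediate
9 | dimethyl malonate | COC(=O)CC(=O)OC | starting material
10 | dimethyl 2-{4-(benzyloxy)-5-methoxy-2-[(3,4,5-trimethoxybenzyl)oxy]phenyl}propanedioate | COC(=O)C(C(=O)OC)c1cc(OC)c(OCc2ccccc2)cc1OCc1cc(OC)c(OC)c(OC)c1 | intermediate
11 | methyl 2-{4-(benzyloxy)-5-methoxy-2-[(3,4,5-trimethoxybenzyl)oxy]phenyl}acetate | COC(=O)Cc1cc(OC)c(OCc2ccccc2)cc1OCc1cc(OC)c(OC)c(OC)c1 | intermediate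
12 | 4-acetamidobenzenesulfonyl azide (p-ABSA) | CC(=O)Nc1ccc(cc1)S(=O)(=O)N=[N+]=[N-] | starting material
13 | methyl 2-{4-(benzyloxy)-5-methoxy-2-[(3,4,5-trimethoxybenzyl)oxy]phenyl}-2-diazoacetate | COC(=O)C(=[N+]=[N-])c1cc(OC)c(OCc2ccccc2)cc1OCc1cc(OC)c(OC)c(OC)c1 | intermediate
14 | methyl (2R,3S)-6-(benzyloxy)-5-methoxy-2-(3,4,5-trimethoxyphenyl)-2,3-dihydro-1-benzofuran-3-carboxylate | COc1cc2c(cc1OCc1ccccc1)O[C@@H](c1cc(OC)c(OC)c(OC)c1)[C@H]2C(=O)OC | intermediate
15 | [(2R,3R)-6-(benzyloxy)-5-methoxy-2-(3,4,5-trimethoxyphenyl)-2,3-dihydro-1-benzofuran-3-yl]methanol | COc1cc2c(cc1OCc1ccccc1)O[C@@H](c1cc(OC)c(OC)c(OC)c1)[C@H]2CO | intermediate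
16 | methanesulfonyl chloride | CS(=O)(=O)Cl | starting material
17 | [(2R,3R)-6-(benzyloxy)-5-methoxy-2-(3,4,5-trimethoxyphenyl)-2,3-dihydro-1-benzofuran-3-yl]methyl methanesulfonate | COc1cc2c(cc1OCc1ccccc1)O[C@@H](c1cc(OC)c(OC)c(OC)c1)[C@H]2COS(C)(=O)=O | intermediate
18 | (2R,3S)-6-(benzyloxy)-5-methoxy-3-methyl-2-(3,4,5-trimethoxyphenyl)-2,3-dihydro-1-benzofuran | COc1cc2c(cc1OCc1ccccc1)O[C@@H](c1cc(OC)c(OC)c(OC)c1)[C@H]2C | intermediate
19 | (2R,3S)-5-methoxy-3-methyl-2-(3,4,5-trimethoxyphenyl)-2,3-dihydro-1-benzofuran-6-ol | COc1cc2c(cc1O)O[C@@H](c1cc(OC)c(OC)c(OC)c1)[C@H]2C | intermediate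
20 | allyl methyl carbonate | C=CCOC(=O)OC | starting material
21 | (2R,3S)-5-methoxy-3-methyl-6-(prop-2-en-1-yloxy)-2-(3,4,5-trimethoxyphenyl)-2,3-dihydro-1-benzofuran | COc1cc2c(cc1OCC=C)O[C@@H](c1cc(OC)c(OC)c(OC)c1)[C@H]2C | intermediate
22 | (2R,3S,3aS)-5-methoxy-3-methyl-3a-(prop-2-en-1-yl)-2-(3,4,5-trimethoxyphenyl)-3,3a-dihydro-1-benzofuran-6(2H)-one | C=CC[C@]12C=C(OC)C(=O)C=C1O[C@@H](c1cc(OC)c(OC)c(OC)c1)[C@H]2C | target

## Count and risks

Total step count: 12. Longest linear sequence: 12 steps (from 1; the route is fully linear).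

**Steps most likely to fail**

1. Step 12 (Proposed new method). The ion pair may recombine at oxygen without re-ionising, or through the unsubstituted C7 with rearomatisation, faster than through the substituted C3a, so that the allyl group never reaches the quaternary position. The fallback uses known sigmatropic chemistry, sets out from 19 and returns at 22.
   - Williamson allylation of 19 (allyl bromide, K2CO3, acetone) should give the allyl ether 21 as an isolated compound.
   - Heating 21 (N,N-diethylaniline, about 180 °C, to partial conversion) should start a para-Claisen sequence. An aromatic Claisen shift to the methoxy-bearing C5 gives (2R,3S,5R)-5-methoxy-3-methyl-5-(prop-2-en-1-yl)-2-(3,4,5-trimethoxyphenyl)-2,3-dihydro-1-benzofuran-6(5H)-one F1, and a Cope shift across the same face of ring B carries the allyl group to C3a to give 22.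
   - Both C5 epimers of the ortho dienone form reversibly, but only the one with the allyl group anti to the C3 methyl group has an unhindered path to C3a.
   - The competing ortho shift to C7 is expected to take part of the material; its phenolic product is removed by base extraction and unreacted 21 is recycled.

2. Step 7. Enantioselectivity or the cis preference may erode on this electron-rich substrate, or the carbenoid may be diverted to an oxonium ylide and a 1,2-shift. The fallback moves stereocontrol into the substrate, sets out from 11 and returns at 15.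
   - Saponification of 11 (LiOH, THF/H2O, then HCl) gives 2-{4-(benzyloxy)-5-methoxy-2-[(3,4,5-trimethoxybenzyl)oxy]phenyl}acetic acid F2.
   - Steglich esterification with the matched enantiomer of pantolactone (DCC, DMAP, CH2Cl2) gives 4,4-dimethyl-2-oxooxolan-3-yl 2-{4-(benzyloxy)-5-methoxy-2-[(3,4,5-trimethoxybenzyl)oxy]phenyl}acetate F3.
   - Diazo transfer (p-ABSA, DBU) gives 4,4-dimethyl-2-oxooxolan-3-yl 2-{4-(benzyloxy)-5-methoxy-2-[(3,4,5-trimethoxybenzyl)oxy]phenyl}-2-diazoacetate F4.
   - Insertion under the same class of cis-selective phthalimido carboxylate catalyst gives 4,4-dimethyl-2-oxooxolan-3-yl (2R,3S)-6-(benzyloxy)-5-methoxy-2-(3,4,5-trimethoxyphenyl)-2,3-dihydro-1-benzofuran-3-carboxylate F5. The auxiliary adds a second control element, and the two cis products are now diastereomers that can be separated by chromatography or crystallisation; the matched auxiliary/catalyst pairing is chosen by test.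
   - LiAlH4 reduces F5 to 15.

3. Step 4. Oxidative addition into the electron-rich, ortho-substituted aryl bromide may be slow, so that protodebromination competes with coupling. The fallback replaces the cross-coupling by organolithium chemistry, sets out from 8 and returns at 13, bypassing steps 5 and 6.
   - Bromine–lithium exchange on 8 (n-BuLi, THF, −78 °C) and addition of the aryllithium to excess dimethyl oxalate gives methyl 2-{4-(benzyloxy)-5-methoxy-2-[(3,4,5-trimethoxybenzyl)oxy]phenyl}-2-oxoacetate F6.
   - Condensation with 4-methylbenzenesulfonohydrazide (MeOH, rt) gives methyl 2-{4-(benzyloxy)-5-methoxy-2-[(3,4,5-trimethoxybenzyl)oxy]phenyl}-2-[2-(4-methylbenzenesulfonyl)hydrazinylidene]acetate F7.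
   - Bamford–Stevens-type elimination of sulfinate (DBU, CH2Cl2, rt) gives 13.

## Further compounds

F1 | step 12 | (2R,3S,5R)-5-methoxy-3-methyl-5-(prop-2-en-1-yl)-2-(3,4,5-trimethoxyphenyl)-2,3-dihydro-1-benzofuran-6(5H)-one | C=CC[C@@]1(OC)C=C2C(=CC1=O)O[C@@H](c1cc(OC)c(OC)c(OC)c1)[C@H]2C
F2 | step 7 | 2-{4-(benzyloxy)-5-methoxy-2-[(3,4,5-trimethoxybenzyl)oxy]phenyl}acetic acid | OC(=O)Cc1cc(OC)c(OCc2ccccc2)cc1OCc1cc(OC)c(OC)c(OC)c1
F3 | step 7 | 4,4-dimethyl-2-oxooxolan-3-yl 2-{4-(benzyloxy)-5-methoxy-2-[(3,4,5-trimethoxybenzyl)oxy]phenyl}acetate (one enantiomer; the pantolactone unit is drawn without its configuration throughout F3–F5) | O=C(Cc1cc(OC)c(OCc2ccccc2)cc1OCc1cc(OC)c(OC)c(OC)c1)OC1C(=O)OCC1(C)C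
F4 | step 7 | 4,4-dimethyl-2-oxooxolan-3-yl 2-{4-(benzyloxy)-5-methoxy-2-[(3,4,5-trimethoxybenzyl)oxy]phenyl}-2-diazoacetate | [N-]=[N+]=C(C(=O)OC1C(=O)OCC1(C)C)c1cc(OC)c(OCc2ccccc2)cc1OCc1cc(OC)c(OC)c(OC)c1
F5 | step 7 | 4,4-dimethyl-2-oxooxolan-3-yl (2R,3S)-6-(benzyloxy)-5-methoxy-2-(3,4,5-trimethoxyphenyl)-2,3-dihydro-1-benzofuran-3-carboxylate | COc1cc2c(cc1OCc1ccccc1)O[C@@H](c1cc(OC)c(OC)c(OC)c1)[C@H]2C(=O)OC1C(=O)OCC1(C)C
F6 | step 4 | methyl 2-{4-(benzyloxy)-5-methoxy-2-[(3,4,5-trimethoxybenzyl)oxy]phenyl}-2-oxoacetate | COC(=O)C(=O)c1cc(OC)c(OCc2ccccc2)cc1OCc1cc(OC)c(OC)c(OC)c1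
F7 | step 4 | methyl 2-{4-(benzyloxy)-5-methoxy-2-[(3,4,5-trimethoxybenzyl)oxy]phenyl}-2-[2-(4-methylbenzenesulfonyl)hydrazinylidene]acetate | COC(=O)C(=NNS(=O)(=O)c1ccc(C)cc1)c1cc(OC)c(OCc2ccccc2)cc1OCc1cc(OC)c(OC)c(OC)c1
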